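The rate constants are assumed; the rest is arithmetic.

I bracketed.

solid substrate 0.050 M; enzyme 0.0029 mol%; time 30 min

* amount of product at 30 min, in percent of the solid substrate charged
* concentration of starting material in solution at 30 min, in percent of saturation

    starting material + enzyme → product + enzyme, rate k1*[starting material]*[enzyme]/(1 + ([starting material]/Km1) + ([starting material]/Ksi1)^2) (Km1 = 21.7 mM, Ksi1 = 5.49 mM, k1 = 2.52 × 10⁶ /M/s)
    solid substrate ⇌ starting material, rate k2*(cs2 - [starting material]) while solid is left; crystals form when [starting material] > cs2 (cs2 = 38 mM, k2 = 2.67 × 10⁻⁴ /s)

- as a solid, counted per litre of solution: solid substrate
- at the start none of the solid substrate is in solution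
- starting material means what is dissolved; the solid is not counted in it
- run time (flask): 30 min

From above, I took an empty solution, where dissolving runs fastest. I called the delivery ceiling the fraction of the charge going into solution per minute while the solution is empty, the dissolution coefficient times the solubility over the charge: 0.0122 /min. Over 30 min that allows 36.5% as product, with at least 63.5% of the charge still solid.

From below, I tried a solution at 1.00% of saturation. With the enzyme's first-order constant of 3.65 /s, it would remove 1.63 /min of the charge there, far faster than the ceiling. So I expected the level to stay below that mark, dissolving to be the rate-limiting step, and product to reach at least 35.4%.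

To tighten this, I set the enzyme's removal, pseudo-first-order at such levels, equal to the ceiling. They cross at about 0.00731% of saturation, which is 0.00555% of the charge, and my lower estimate rises to 36.5%.

The forecast said 36.5% and 0.0073%: “The process is dissolution-limited and zero-order.” Its yield stood at my ceiling.

The flask gave 36.5% and 0.00731%. While solid substrate stood there, still 63.5% of the charge at 30.0 min, product grew steadily, from 3.65% at 3.00 min to 18.3% at 15.0 min. Meanwhile starting material stayed at 0.00555% of the charge, and the enzyme at 100% of its own charge. With half the dissolution coefficient, the flask gave 18.3% at 30 min, so the forecast's yield would no longer have held. For the same flask read at 8.0 min the ceiling gives 9.76%, and that flask held 9.73% product.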